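**Strategy**

Everything rests on cutting the O1–C2 bond of the 2,3-dihydrobenzofuran. C2 is benzylic to a 4-hydroxy-3-methoxyphenyl ring and also bears the furan oxygen O1, so the ring-opened carbinol can ionise, with loss of water, to a para-quinone methide in which C2 is the exocyclic methide carbon. In one operation the phenol oxygen on C7a adds to that carbon, closing the five-membered O1–C2–C3–C3a–C7a ring, returning the guaiacyl ring to aromaticity and setting C2 trans to C3. The precursor is a (1R,2S)-1,2-diarylpropan-1-ol from an Evans aldol: both phenols free, C3 already (S), the C9 oxygen as a TBDPS ether and the propyl-chain oxygen as a TBS ether.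

Key step: step 13

**Remarks**

- Locants: O1, C2, C3, C3a–C7a for the dihydrobenzofuran; C9 is the CH2O carbon on C3. In open-chain compounds the carbinol carbon is called "future C2" and its neighbour "future C3".
- Assumption: 4-(benzyloxy)-3-methoxybenzaldehyde 15 is bought (it is one benzylation away from vanillin). Alcohol 3 is also a catalogue compound, so step 1 can be skipped.
- The configuration of the carbinol carbon in 18–21 is erased in step 13, so only the future C3 has to be controlled beforehand.
- Design choice: the C9 oxygen is silylated before the ring closure. This blocks loss of formaldehyde from the quinone methide and leaves a single protecting group to remove at the end.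

**Route**

Step 1
Reactants: 1 eugenol
Product: 3 3-(4-hydroxy-3-methoxyphenyl)propan-1-ol, via bis-9-BBN adduct 2 (not isolated)
Conditions: 9-BBN (2.2 equiv), THF, 0 °C → rt; then aq. NaOH, 30% H2O2, 0 °C → rt
Reagents that add atoms: hydrogen peroxide, OO
Why: Hydroboration–oxidation places boron on the terminal CH2 of the allyl group (the phenol only consumes one B–H as a borinate that is hydrolysed on work-up), and alkaline peroxide replaces boron by hydroxyl.

Step 2
Reactants: 3 3-(4-hydroxy-3-methoxyphenyl)propan-1-ol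
Product: 4 3-[4-(allyloxy)-3-methoxyphenyl]propan-1-ol
Conditions: allyl bromide, K2CO3, acetone, reflux
Reagents that add atoms: allyl bromide, C=CCBr
Why: Williamson ether synthesis in which carbonate deprotonates only the phenol (pKa about 10), so the aliphatic alcohol stays free.

Step 3
Reactants: 4 3-[4-(allyloxy)-3-methoxyphenyl]propan-1-ol
Product: 6 2-allyl-4-(3-hydroxypropyl)-6-methoxyphenol, via ortho-allyl cyclohexadienone 5 (not isolated)
Conditions: N,N-diethylaniline, 195 °C, sealed tube
Reagents that add atoms: none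
Why: Aromatic Claisen rearrangement, a [3,3]-shift that delivers the allyl group to the only ortho carbon bearing hydrogen (the other is blocked by OMe), followed by tautomerisation of the dienone to the phenol.

Step 4
Reactants: 6 2-allyl-4-(3-hydroxypropyl)-6-methoxyphenol
Product: 7 3-[3-allyl-4-(benzyloxy)-5-methoxyphenyl]propan-1-ol
Conditions: BnBr, K2CO3, DMF, rt → 50 °C
Reagents that add atoms: benzyl bromide, BrCc1ccccc1
Why: Williamson benzylation of the phenoxide, again selective over the aliphatic alcohol under carbonate conditions, puts a hydrogenolysable group on the oxygen that becomes O1.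

Step 5
Reactants: 7 3-[3-allyl-4-(benzyloxy)-5-methoxyphenyl]propan-1-ol
Product: 8 [3-(3-allyl-4-(benzyloxy)-5-methoxyphenyl)propoxy](tert-butyl)dimethylsilane
Conditions: TBSCl, imidazole, CH2Cl2, 0 °C → rt
Reagents that add atoms: tert-butyl(chloro)dimethylsilane, CC(C)(C)[Si](C)(C)Cl
Why: Imidazole-mediated silylation of the only free hydroxyl masks the chain alcohol for the enolate and hydride chemistry that follows.

Step 6
Reactants: 8 [3-(3-allyl-4-(benzyloxy)-5-methoxyphenyl)propoxy](tert-butyl)dimethylsilane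
Product: 10 2-{2-(benzyloxy)-5-[3-(tert-butyldimethylsilyloxy)propyl]-3-methoxyphenyl}acetaldehyde, via vicinal diol 9 (not isolated)
Conditions: OsO4 (2 mol%), NaIO4 (4 equiv), 2,6-lutidine, dioxane/H2O (3:1), rt; crude aldehyde taken on directly
Reagents that add atoms: osmium tetroxide, O=[Os](=O)(=O)=O; sodium periodate, [Na+].[O-]I(=O)(=O)=O
Why: Lemieux–Johnson oxidation, in which catalytic osmylation of the terminal alkene and periodate cleavage of the diol remove the terminal carbon, with 2,6-lutidine suppressing over-oxidation and the benzyl and silyl ethers inert.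

Step 7
Reactants: 10 2-{2-(benzyloxy)-5-[3-(tert-butyldimethylsilyloxy)propyl]-3-methoxyphenyl}acetaldehyde
Product: 11 2-{2-(benzyloxy)-5-[3-(tert-butyldimethylsilyloxy)propyl]-3-methoxyphenyl}acetic acid
Conditions: NaClO2, NaH2PO4, 2-methyl-2-butene, t-BuOH/H2O, 0 °C → rt
Reagents that add atoms: sodium chlorite, [Na+].[O-]Cl=O
Why: Pinnick oxidation converts the aldehyde to the acid under buffered conditions, with 2-methyl-2-butene scavenging hypochlorous acid so that the electron-rich ring is not chlorinated.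

Step 8
Reactants: 11 2-{2-(benzyloxy)-5-[3-(tert-butyldimethylsilyloxy)propyl]-3-methoxyphenyl}acetic acid; 12 (R)-4-benzyl-2-oxazolidinone
Product: 14 (R)-4-benzyl-3-(2-{2-(benzyloxy)-5-[3-(tert-butyldimethylsilyloxy)propyl]-3-methoxyphenyl}acetyl)oxazolidin-2-one, via mixed pivalic anhydride 13 (not isolated)
Conditions: PivCl, Et3N, THF, −20 °C; then LiCl, 12, −20 °C → rt
Reagents that add atoms: none
Why: N-Acylation of the oxazolidinone through the mixed pivalic anhydride, whose hindered pivaloyl carbonyl is not attacked, so the arylacetyl group is transferred to nitrogen.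

Step 9
Reactants: 14 (R)-4-benzyl-3-(arylacetyl)oxazolidin-2-one; 15 4-(benzyloxy)-3-methoxybenzaldehyde
Product: 18 (4R)-4-benzyl-3-[(2R,3R)-2-{2-(benzyloxy)-5-[3-(tert-butyldimethylsilyloxy)propyl]-3-methoxyphenyl}-3-[4-(benzyloxy)-3-methoxyphenyl]-3-hydroxypropanoyl]oxazolidin-2-one, via Z-boron enolate 16 (not isolated), via boron aldolate 17 (not isolated)
Conditions: Bu2BOTf, i-Pr2NEt, CH2Cl2, −78 → 0 °C; then 15, −78 → 0 °C; pH 7 buffer, MeOH, 30% H2O2, 0 °C
Reagents that add atoms: none
Why: Evans syn-aldol reaction, in which the Z-boron enolate reacts through a chair Zimmerman–Traxler transition state on the enolate face away from the auxiliary benzyl group (carbonyl dipoles opposed), setting the α-carbon as (R) in the imide (the future C3, (S) once the carbonyl is a CH2O group) and the carbinol as (R), of which only the former matters later.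

Step 10
Reactants: 18 Evans syn-aldol adduct
Product: 19 (1R,2S)-2-{2-(benzyloxy)-5-[3-(tert-butyldimethylsilyloxy)propyl]-3-methoxyphenyl}-1-[4-(benzyloxy)-3-methoxyphenyl]propane-1,3-diol
Conditions: LiBH4, MeOH (1 equiv), THF, 0 °C
Reagents that add atoms: none
Why: Reductive removal of the auxiliary with LiBH4 (hydride attacks the exocyclic imide carbonyl), run cold to avoid retro-aldol cleavage or epimerisation of the benzylic α-centre, should give the 1,3-diol and return the auxiliary.

Step 11
Reactants: 19 (1R,2S)-1,3-diol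
Product: 20 (1R,2S)-2-{2-(benzyloxy)-5-[3-(tert-butyldimethylsilyloxy)propyl]-3-methoxyphenyl}-1-[4-(benzyloxy)-3-methoxyphenyl]-3-(tert-butyldiphenylsilyloxy)propan-1-ol
Conditions: TBDPSCl (1.1 equiv), imidazole, CH2Cl2, 0 °C → rt
Reagents that add atoms: tert-butyl(chloro)diphenylsilane, CC(C)(C)[Si](Cl)(c1ccccc1)c1ccccc1
Why: Chemoselective silylation, since the bulky silyl chloride reacts with the primary hydroxyl and not with the hindered secondary benzylic one, placing on C9 an acid-stable group that differentiates it from the chain oxygen.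

Step 12
Reactants: 20 C9-O-TBDPS dibenzyl ether
Product: 21 (1R,2S)-3-(tert-butyldiphenylsilyloxy)-2-{2-hydroxy-3-methoxy-5-[3-(tert-butyldimethylsilyloxy)propyl]phenyl}-1-(4-hydroxy-3-methoxyphenyl)propan-1-ol
Conditions: H2 (1 atm), 10% Pd/C, EtOAc, rt, stopped at full conversion
Reagents that add atoms: none
Why: Catalytic hydrogenolysis of the two aryl benzyl ethers, which are cleaved much faster than the benzylic C–OH bond in a neutral aprotic solvent, while the silyl ethers are untouched.

Step 13
Reactants: 21 bisphenol carbinol (cyclisation precursor)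
Product: 23 4-[(2R,3S)-5-[3-(tert-butyldimethylsilyloxy)propyl]-3-[(tert-butyldiphenylsilyloxy)methyl]-7-methoxy-2,3-dihydrobenzofuran-2-yl]-2-methoxyphenol, via para-quinone methide 22 (not isolated)
Conditions: CSA (0.1 equiv), 4 Å MS, CH2Cl2 (0.01 M), 0 °C → rt
Reagents that add atoms: none
Why: Catalytic acid protonates the benzylic hydroxyl of the 4-hydroxy-3-methoxyphenyl carbinol and water leaves with push from the para oxygen, giving para-quinone methide 22 (or its O-protonated benzylic cation), in which the future C2 is the exocyclic electrophilic carbon. The closest known reaction type is the acid-induced cyclisation of para-hydroxybenzylic alcohols carrying a 2-hydroxyaryl group on the adjacent carbon to trans-2-aryl-2,3-dihydrobenzofurans, i.e. a 1,6-conjugate addition of a phenol to a para-quinone methide. The furan ring closes in 5-exo-trig fashion: the phenolic oxygen on the future C7a attacks the exocyclic carbon, the O1–C2 bond forms and the cyclohexadienone returns to an aromatic phenol. The new C2 stereocentre is set by the existing C3 centre: with the C3–H bond eclipsing the exocyclic double bond to avoid allylic strain, the oxygen adds on the face that leaves the aryl group anti to the bulky CH2OTBDPS group, and because the benzylic C2–O1 bond can re-ionise under the same acid any cis isomer should drain to the more stable trans (2R,3S) compound, while the carbinol configuration of 21 is erased and irrelevant. The step needs O-cyclisation to beat proton loss from C3 (stilbene formation, and with it loss of the C3 configuration), loss of formaldehyde and intermolecular trapping; the five-membered intramolecular closure is inherently fast, the silylated C9 oxygen cannot fragment in a retro-Prins sense, high dilution disfavours oligomers, and the sieves keep the water formed from hydrolysing the TBS ether.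

Step 14
Reactants: 23 trans-dihydrobenzofuran (chain OTBS, C9-OTBDPS)
Product: 24 4-[(2R,3S)-3-[(tert-butyldiphenylsilyloxy)methyl]-5-(3-hydroxypropyl)-7-methoxy-2,3-dihydrobenzofuran-2-yl]-2-methoxyphenol
Conditions: CSA (0.1 equiv), MeOH/CH2Cl2 (1:1), 0 °C
Reagents that add atoms: none
Why: Acid-catalysed methanolysis of a silyl ether, in which the primary alkyl TBS ether is cleaved far faster than the primary TBDPS ether, and the cyclic benzylic ether survives the short cold exposure because ring closure is the preferred fate of any cation formed at C2.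

Step 15
Reactants: 24 chain alcohol; 25 (E)-ferulic acid
Product: 27 3-[(2R,3S)-3-[(tert-butyldiphenylsilyloxy)methyl]-2-(4-hydroxy-3-methoxyphenyl)-7-methoxy-2,3-dihydrobenzofuran-5-yl]propyl (E)-3-(4-hydroxy-3-methoxyphenyl)prop-2-enoate, via alkoxyphosphonium ferulate 26 (not isolated)
Conditions: 25 (1.3 equiv), PPh3, DIAD, THF, 0 °C → rt
Reagents that add atoms: none
Why: Mitsunobu esterification, in which the betaine is protonated by the carboxylic acid (pKa about 4.5) and not by the guaiacyl phenols (pKa about 10), so the carboxylate is the only anionic nucleophile and displaces triphenylphosphine oxide from the one primary alkoxyphosphonium ion available, with no stereocentre or alkene geometry touched.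

Step 16
Reactants: 27 C9-O-TBDPS feruloyl ester
Product: 28 3-[(2R,3S)-2-(4-hydroxy-3-methoxyphenyl)-3-(hydroxymethyl)-7-methoxy-2,3-dihydrobenzofuran-5-yl]propyl (E)-3-(4-hydroxy-3-methoxyphenyl)prop-2-enoate (CNP0149450.1)
Conditions: TBAF, AcOH (1:1), THF, 0 °C → rt
Reagents that add atoms: none
Why: Fluoride-induced desilylation of the primary TBDPS ether, with acetic acid keeping the medium from becoming basic enough to harm the cinnamate ester or the phenol-bearing dihydrobenzofuran.

**Compound list**

1 | eugenol (4-allyl-2-methoxyphenol) | C=CCc1ccc(O)c(OC)c1 | starting material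
2 | bis-9-BBN adduct of eugenol (B-alkyl-9-BBN at the chain terminus, phenol as 9-BBN borinate) | COc1cc(CCCB2C3CCCC2CCC3)ccc1OB1C2CCCC1CCC2 | intermediate (not isolated)
3 | 3-(4-hydroxy-3-methoxyphenyl)propan-1-ol | COc1cc(CCCO)ccc1O | intermediate
4 | 3-[4-(allyloxy)-3-methoxyphenyl]propan-1-ol | COc1cc(CCCO)ccc1OCC=C | intermediate
5 | 6-allyl-4-(3-hydroxypropyl)-2-methoxycyclohexa-2,4-dien-1-one (racemic) | O=C1C(OC)=CC(CCCO)=CC1CC=C | intermediate (not isolated)
6 | 2-allyl-4-(3-hydroxypropyl)-6-methoxyphenol | COc1cc(CCCO)cc(CC=C)c1O | intermediate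
7 | 3-[3-allyl-4-(benzyloxy)-5-methoxyphenyl]propan-1-ol | COc1cc(CCCO)cc(CC=C)c1OCc1ccccc1 | intermediate
8 | TBS ether of 7 | COc1cc(CCCO[Si](C)(C)C(C)(C)C)cc(CC=C)c1OCc1ccccc1 | intermediate
9 | 3-{2-(benzyloxy)-5-[3-(TBS-oxy)propyl]-3-methoxyphenyl}propane-1,2-diol (racemic) | COc1cc(CCCO[Si](C)(C)C(C)(C)C)cc(CC(O)CO)c1OCc1ccccc1 | intermediate (not isolated)
10 | 2-{2-(benzyloxy)-5-[3-(TBS-oxy)propyl]-3-methoxyphenyl}acetaldehyde | COc1cc(CCCO[Si](C)(C)C(C)(C)C)cc(CC=O)c1OCc1ccccc1 | intermediate
11 | 2-{2-(benzyloxy)-5-[3-(TBS-oxy)propyl]-3-methoxyphenyl}acetic acid | COc1cc(CCCO[Si](C)(C)C(C)(C)C)cc(CC(=O)O)c1OCc1ccccc1 | intermediate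
12 | (R)-4-benzyl-2-oxazolidinone | O=C1N[C@H](Cc2ccccc2)CO1 | starting material
13 | mixed anhydride of acid 11 with pivalic acid | COc1cc(CCCO[Si](C)(C)C(C)(C)C)cc(CC(=O)OC(=O)C(C)(C)C)c1OCc1ccccc1 | intermediate (not isolated)
14 | (R)-4-benzyl-3-(arylacetyl)oxazolidin-2-one (aryl = 2-benzyloxy-3-methoxy-5-[3-(TBS-oxy)propyl]phenyl) | COc1cc(CCCO[Si](C)(C)C(C)(C)C)cc(CC(=O)N2C(=O)OC[C@H]2Cc2ccccc2)c1OCc1ccccc1 | intermediate
15 | 4-(benzyloxy)-3-methoxybenzaldehyde | COc1cc(C=O)ccc1OCc1ccccc1 | starting material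
16 | Z-dibutylboron enolate of imide 14 | COc1cc(CCCO[Si](C)(C)C(C)(C)C)cc(/C=C(\OB(CCCC)CCCC)N2C(=O)OC[C@H]2Cc2ccccc2)c1OCc1ccccc1 | intermediate (not isolated)
17 | dibutylboron aldolate of 18 (O–BBu2 on the carbinol oxygen) | COc1cc(CCCO[Si](C)(C)C(C)(C)C)cc([C@@H](C(=O)N2C(=O)OC[C@H]2Cc2ccccc2)[C@@H](OB(CCCC)CCCC)c2ccc(OCc3ccccc3)c(OC)c2)c1OCc1ccccc1 | intermediate (not isolated)
18 | (4R)-4-benzyl-3-[(2R,3R)-2-aryl-3-[4-(benzyloxy)-3-methoxyphenyl]-3-hydroxypropanoyl]oxazolidin-2-one (aryl as in 14) | COc1cc(CCCO[Si](C)(C)C(C)(C)C)cc([C@@H](C(=O)N2C(=O)OC[C@H]2Cc2ccccc2)[C@@H](O)c2ccc(OCc3ccccc3)c(OC)c2)c1OCc1ccccc1 | intermediate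
19 | (1R,2S)-2-{2-(benzyloxy)-5-[3-(TBS-oxy)propyl]-3-methoxyphenyl}-1-[4-(benzyloxy)-3-methoxyphenyl]propane-1,3-diol | COc1cc(CCCO[Si](C)(C)C(C)(C)C)cc([C@@H](CO)[C@@H](O)c2ccc(OCc3ccccc3)c(OC)c2)c1OCc1ccccc1 | intermediate
20 | 3-O-TBDPS ether of 19, (1R,2S) | COc1cc(CCCO[Si](C)(C)C(C)(C)C)cc([C@@H](CO[Si](c2ccccc2)(c2ccccc2)C(C)(C)C)[C@@H](O)c2ccc(OCc3ccccc3)c(OC)c2)c1OCc1ccccc1 | intermediate
21 | (1R,2S)-3-(TBDPS-oxy)-2-{2-hydroxy-3-methoxy-5-[3-(TBS-oxy)propyl]phenyl}-1-(4-hydroxy-3-methoxyphenyl)propan-1-ol | COc1cc(CCCO[Si](C)(C)C(C)(C)C)cc([C@@H](CO[Si](c2ccccc2)(c2ccccc2)C(C)(C)C)[C@@H](O)c2ccc(O)c(OC)c2)c1O | intermediate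
22 | para-quinone methide from 21 (exocyclic C=C at the future C2, future C3 unchanged, alkene geometry undefined) | COc1cc(CCCO[Si](C)(C)C(C)(C)C)cc([C@@H](CO[Si](c2ccccc2)(c2ccccc2)C(C)(C)C)C=C2C=CC(=O)C(OC)=C2)c1O | intermediate (not isolated)
23 | 4-[(2R,3S)-5-[3-(TBS-oxy)propyl]-3-[(TBDPS-oxy)methyl]-7-methoxy-2,3-dihydrobenzofuran-2-yl]-2-methoxyphenol (trans) | CC(C)(C)[Si](C)(C)OCCCc1cc(OC)c2c(c1)[C@@H](CO[Si](c1ccccc1)(c1ccccc1)C(C)(C)C)[C@H](c1ccc(O)c(OC)c1)O2 | intermediate
24 | 4-[(2R,3S)-3-[(TBDPS-oxy)methyl]-5-(3-hydroxypropyl)-7-methoxy-2,3-dihydrobenzofuran-2-yl]-2-methoxyphenol | OCCCc1cc(OC)c2c(c1)[C@@H](CO[Si](c1ccccc1)(c1ccccc1)C(C)(C)C)[C@H](c1ccc(O)c(OC)c1)O2 | intermediate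
25 | (E)-ferulic acid | COc1cc(/C=C/C(=O)O)ccc1O | starting material
26 | alkoxytriphenylphosphonium ferulate of 24 (ion pair) | c1ccc(cc1)[P+](c1ccccc1)(c1ccccc1)OCCCc1cc(OC)c2c(c1)[C@@H](CO[Si](c1ccccc1)(c1ccccc1)C(C)(C)C)[C@H](c1ccc(O)c(OC)c1)O2.COc1cc(/C=C/C(=O)[O-])ccc1O | intermediate (not isolated)
27 | C9-O-TBDPS ether of the target, (2R,3S), (E) | COc1cc(/C=C/C(=O)OCCCc2cc(OC)c3c(c2)[C@@H](CO[Si](c2ccccc2)(c2ccccc2)C(C)(C)C)[C@H](c2ccc(O)c(OC)c2)O3)ccc1O | intermediate
28 | 3-[(2R,3S)-2-(4-hydroxy-3-methoxyphenyl)-3-(hydroxymethyl)-7-methoxy-2,3-dihydrobenzofuran-5-yl]propyl (E)-ferulate | COc1cc(/C=C/C(=O)OCCCc2cc(OC)c3c(c2)[C@@H](CO)[C@H](c2ccc(O)c(OC)c2)O3)ccc1O | target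

**Step count and risks**

Total step count: 16. Longest linear sequence: 16 steps (eugenol 1 → 28); 12, 15 and 25 are bought.

Three steps most likely to fail:

1. Step 13 (ring closure). The quinone methide may lose the proton on C3 instead of being trapped, which gives a stilbene and, if reversible, erodes the C3 configuration. It may also be captured by a phenol of a second molecule, or the trans preference may be incomplete. Partial loss of the chain TBS group would be harmless, because step 14 removes it. Fallback (sets out from 21, returns at 23): the quinone methide would be generated without acid. Bromotrimethylsilane in CH2Cl2 at 0 °C should convert the para-hydroxybenzylic alcohol of 21 into the benzylic bromide F1 (either epimer serves). Shaking the cold solution with saturated aqueous NaHCO3 then removes HBr, the same quinone methide 22 forms by 1,6-elimination, and the phenoxide closes the ring to 23. This is the known bromide/bicarbonate entry to quinone methides.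

2. Step 12 (hydrogenolysis). Once the para-phenol is freed, the benzylic C–OH bond becomes prone to reductive cleavage, or to ionisation on an acidic catalyst batch followed by reduction. Fallback (sets out from 20, returns at 23): the carbinol would be masked first. TESOTf/2,6-lutidine at −78 °C should silylate the only free hydroxyl of 20 to give the benzylic triethylsilyl ether F2. Hydrogenolysis as in step 12 should then give the bisphenol silyl ether F3, the bulky silyloxy group being a poor leaving group on palladium. Under the conditions of step 13, F3 should ionise with loss of triethylsilanol to the same quinone methide 22 and close to 23.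

3. Step 15 (esterification with free phenols). A phenol may be O-alkylated by the alkoxyphosphonium ion, or conversion may stall. Fallback (sets out from 23, returns at 28): a fully protected carbodiimide esterification. The phenol of 23 would be silylated (TBSCl, imidazole, DMF) to the aryl TBS ether F4. The primary alkyl TBS ether would then be cleaved selectively (CSA, MeOH, 0 °C; aryl TBS and TBDPS ethers are much less acid-labile) to the chain alcohol F5. Ferulic acid 25 would be bis-silylated (TBSCl, imidazole) to the silyl ester silyl ether F6, and the silyl ester hydrolysed (AcOH/THF/H2O) to 4-O-TBS-ferulic acid F7. Steglich coupling of F5 with F7 (EDC·HCl, DMAP, CH2Cl2) should give the tris-silyl ester F8, and buffered TBAF as in step 16 should remove all three silyl groups to give 28.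

**Further compounds**

F1 | step 13 | (2S)-1-bromo-3-(TBDPS-oxy)-2-{2-hydroxy-3-methoxy-5-[3-(TBS-oxy)propyl]phenyl}-1-(4-hydroxy-3-methoxyphenyl)propane (epimers at C1) | COc1cc(CCCO[Si](C)(C)C(C)(C)C)cc([C@@H](CO[Si](c2ccccc2)(c2ccccc2)C(C)(C)C)C(Br)c2ccc(O)c(OC)c2)c1O
F2 | step 12 | 1-O-triethylsilyl ether of 20 | COc1cc(CCCO[Si](C)(C)C(C)(C)C)cc([C@@H](CO[Si](c2ccccc2)(c2ccccc2)C(C)(C)C)[C@@H](O[Si](CC)(CC)CC)c2ccc(OCc3ccccc3)c(OC)c2)c1OCc1ccccc1
F3 | step 12 | 1-O-triethylsilyl ether of 21 | COc1cc(CCCO[Si](C)(C)C(C)(C)C)cc([C@@H](CO[Si](c2ccccc2)(c2ccccc2)C(C)(C)C)[C@@H](O[Si](CC)(CC)CC)c2ccc(O)c(OC)c2)c1O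
F4 | step 15 | aryl TBS ether of 23 | CC(C)(C)[Si](C)(C)OCCCc1cc(OC)c2c(c1)[C@@H](CO[Si](c1ccccc1)(c1ccccc1)C(C)(C)C)[C@H](c1ccc(O[Si](C)(C)C(C)(C)C)c(OC)c1)O2
F5 | step 15 | aryl TBS ether of 24 | OCCCc1cc(OC)c2c(c1)[C@@H](CO[Si](c1ccccc1)(c1ccccc1)C(C)(C)C)[C@H](c1ccc(O[Si](C)(C)C(C)(C)C)c(OC)c1)O2
F6 | step 15 | tert-butyldimethylsilyl (E)-4-O-TBS-ferulate | COc1cc(/C=C/C(=O)O[Si](C)(C)C(C)(C)C)ccc1O[Si](C)(C)C(C)(C)C
F7 | step 15 | (E)-4-O-TBS-ferulic acid | COc1cc(/C=C/C(=O)O)ccc1O[Si](C)(C)C(C)(C)C
F8 | step 15 | tris-silyl ester (C9-O-TBDPS, both phenols as TBS ethers) | COc1cc(/C=C/C(=O)OCCCc2cc(OC)c3c(c2)[C@@H](CO[Si](c2ccccc2)(c2ccccc2)C(C)(C)C)[C@H](c2ccc(O[Si](C)(C)C(C)(C)C)c(OC)c2)O3)ccc1O[Si](C)(C)C(C)(C)C
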